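## Retrosynthetic overview

1. Target 44 ⇐ ketone 43 (global O-debenzylation) ⇐ alcohol 42 (oxidation) ⇐ silyl ether 41; the epimerisable Ar–CH(CH2OH)–C=O centre only appears in the last two steps.
2. 41 ⇐ lactone 39 + benzylic bromide 22 by trans-selective alkylation of the lactone enolate (the convergent C–C bond).
3. 22 ⇐ dihydrobenzofuran 19, whose ring closes by intramolecular oxa-Michael (1,6-) addition of a phenol to the p-quinone methide 18, generated from the aldol-derived phenolic diol 17 (Evans syn-aldol, (S)-auxiliary).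
4. 39 ⇐ Evans alkylation of the succinate-derived imide 35 with benzylic bromide 32, then reduction and lactonisation; 32 ⇐ the enantiomeric Evans syn-aldol ((R)-auxiliary), its carbinol kept as a TBS ether (the future ketone).
5. Both aldol donors ⇐ one arylacetyl chloride 9 (methyl vanillate: O-allylation, Claisen, benzylation, oxidative cleavage, chlorination). Ring order: dihydrobenzofuran (step 10), butyrolactone (step 23), union (step 24).

Assumption: the SMILES is read literally (S at the CH(CH2OH) next to the ketone, trans-3R,4R lactone, trans-2S,3R dihydrobenzofuran); the exocyclic C=C of quinone methide 18 is written without E/Z because both forms give 19.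

## Route

Step 1
Reactants: 1 methyl 4-hydroxy-3-methoxybenzoate (methyl vanillate); 2 allyl bromide
Product: 3 methyl 3-methoxy-4-(prop-2-en-1-yloxy)benzoate
Conditions: K2CO3, acetone, reflux
Reagents that add atoms: none
Why: Williamson ether synthesis (SN2 of the phenoxide on allyl bromide); no stereocentre.

Step 2
Reactants: 3 methyl 3-methoxy-4-(prop-2-en-1-yloxy)benzoate
Product: 5 methyl 4-hydroxy-3-methoxy-5-(prop-2-en-1-yl)benzoate, via ortho-dienone 4 (not isolated)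
Conditions: PhNEt2, 200 °C
Reagents that add atoms: none
Why: Aromatic Claisen [3,3]-sigmatropic rearrangement to the only free ortho position (the other ortho carbon carries OMe, the para carbon the ester), followed by tautomerisation of dienone 4.

Step 3
Reactants: 5 methyl 4-hydroxy-3-methoxy-5-(prop-2-en-1-yl)benzoate
Product: 6 methyl 4-(benzyloxy)-3-methoxy-5-(prop-2-en-1-yl)benzoate
Conditions: BnBr, K2CO3, DMF, 60 °C
Reagents that add atoms: benzyl bromide, BrCc1ccccc1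
Why: Williamson O-benzylation of the phenol; ester and alkene are inert.

Step 4
Reactants: 6 methyl 4-(benzyloxy)-3-methoxy-5-(prop-2-en-1-yl)benzoate
Product: 8 [2-(benzyloxy)-3-methoxy-5-(methoxycarbonyl)phenyl]acetic acid, via aldehyde 7 (not isolated)
Conditions: OsO4 (2 mol %), NaIO4, 2,6-lutidine, dioxane/H2O, rt; crude 7 then NaClO2, NaH2PO4, 2-methyl-2-butene, t-BuOH/H2O, 0 °C → rt
Reagents that add atoms: osmium tetroxide (catalytic), O=[Os](=O)(=O)=O; sodium periodate, [Na+].[O-]I(=O)(=O)=O; sodium chlorite, [Na+].[O-]Cl=O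
Why: Lemieux–Johnson oxidative cleavage of the terminal alkene, then Pinnick oxidation of the crude arylacetaldehyde, neither of which touches the benzyl ether or the ester.

Step 5
Reactants: 8 [2-(benzyloxy)-3-methoxy-5-(methoxycarbonyl)phenyl]acetic acid
Product: 9 methyl 4-(benzyloxy)-3-(2-chloro-2-oxoethyl)-5-methoxybenzoate (arylacetyl chloride)
Conditions: (COCl)2, DMF (cat.), CH2Cl2, 0 °C → rt; evaporated and divided into two portions for steps 6 and 14
Reagents that add atoms: oxalyl chloride, O=C(Cl)C(=O)Cl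
Why: Acyl chloride formation through the DMF-derived chloroiminium (Vilsmeier) catalyst; the benzyl ether and the methyl ester are inert and no stereocentre is involved.

Step 6
Reactants: 9 methyl 4-(benzyloxy)-3-(2-chloro-2-oxoethyl)-5-methoxybenzoate; 10 (4S)-4-benzyl-1,3-oxazolidin-2-one
Product: 12 (4S)-N-arylacetyl oxazolidinone (methyl 4-(benzyloxy)-3-{2-[(4S)-4-benzyl-2-oxo-1,3-oxazolidin-3-yl]-2-oxoethyl}-5-methoxybenzoate), via lithium oxazolidinide 11 (not isolated)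
Conditions: 10, n-BuLi (1.0 equiv), THF, −78 °C; then 9, −78 → 0 °C
Reagents that add atoms: none
Why: N-acylation (nucleophilic acyl substitution) of the lithiated Evans oxazolidinone by the acid chloride, which is far more electrophilic than the methyl benzoate at −78 °C; no new stereocentre.

Step 7
Reactants: 12 (4S)-N-arylacetyl oxazolidinone; 13 4-(benzyloxy)-3-methoxybenzaldehyde
Product: 15 (2S,3S)-syn-aldol adduct, via boron enolate 14 (not isolated)
Conditions: n-Bu2BOTf, i-Pr2NEt, CH2Cl2, 0 °C; 13, −78 → 0 °C; pH 7 buffer, MeOH, 30 % H2O2, 0 °C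
Reagents that add atoms: none
Why: Evans syn-aldol reaction, in which the Z-boron enolate 14 reacts through a Zimmerman–Traxler chair on the face away from the auxiliary benzyl group and sets both new centres as (2S,3S); the aryl-bearing centre is the future C3 of the dihydrobenzofuran.

Step 8
Reactants: 15 (2S,3S)-syn-aldol adduct
Product: 16 (1S,2R)-1,3-diol (methyl 4-(benzyloxy)-3-{(1S,2R)-1-[4-(benzyloxy)-3-methoxyphenyl]-1,3-dihydroxypropan-2-yl}-5-methoxybenzoate)
Conditions: LiBH4, MeOH (1.5 equiv), THF, 0 °C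
Reagents that add atoms: none
Why: Reductive cleavage of the N-acyl oxazolidinone by borohydride, the imide carbonyl being far more electrophilic than the electron-rich methyl benzoate; both stereocentres are untouched (the descriptor at C2 changes only because CH2OH replaces C=O).

Step 9
Reactants: 16 (1S,2R)-1,3-diol
Product: 17 methyl 3-[(1S,2R)-1,3-dihydroxy-1-(4-hydroxy-3-methoxyphenyl)propan-2-yl]-4-hydroxy-5-methoxybenzoate
Conditions: H2 (1 atm), 10 % Pd/C, EtOAc, rt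
Reagents that add atoms: none
Why: Catalytic hydrogenolysis of the two aryl benzyl ethers under neutral conditions frees both phenols while the benzylic carbinol, which needs acid to ionise, is retained.

Step 10
Reactants: 17 methyl 3-[(1S,2R)-1,3-dihydroxy-1-(4-hydroxy-3-methoxyphenyl)propan-2-yl]-4-hydroxy-5-methoxybenzoate
Product: 19 methyl (2S,3R)-2-(4-hydroxy-3-methoxyphenyl)-3-(hydroxymethyl)-7-methoxy-2,3-dihydro-1-benzofuran-5-carboxylate, via quinone methide 18 (not isolated)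
Conditions: p-TsOH·H2O (10 mol %), MeCN (0.02 M), rt
Reagents that add atoms: none
Why: Acid-catalysed dehydration of the p-hydroxybenzyl alcohol gives p-quinone methide 18, and the ortho-phenol of the neighbouring ring closes the dihydrofuran by intramolecular oxa-Michael (1,6-conjugate) addition; the existing C3 centre places the C2 aryl group trans to CH2OH (kinetically preferred and, because the addition is reversible under acid, also the thermodynamic product), giving (2S,3R).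

Step 11
Reactants: 19 methyl (2S,3R)-2-(4-hydroxy-3-methoxyphenyl)-3-(hydroxymethyl)-7-methoxy-2,3-dihydro-1-benzofuran-5-carboxylate
Product: 20 methyl (2S,3R)-2-[4-(benzyloxy)-3-methoxyphenyl]-3-[(benzyloxy)methyl]-7-methoxy-2,3-dihydro-1-benzofuran-5-carboxylate
Conditions: NaH, BnBr, n-Bu4NI (cat.), DMF, 0 °C → rt (BnBr present before NaH is added)
Reagents that add atoms: benzyl bromide, BrCc1ccccc1
Why: Williamson benzylation of the phenoxide and the primary alkoxide in one operation, the phenoxide being capped at once so that it cannot reopen the ring; stereocentres untouched.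

Step 12
Reactants: 20 methyl (2S,3R)-2-[4-(benzyloxy)-3-methoxyphenyl]-3-[(benzyloxy)methyl]-7-methoxy-2,3-dihydro-1-benzofuran-5-carboxylate
Product: 21 {(2S,3R)-2-[4-(benzyloxy)-3-methoxyphenyl]-3-[(benzyloxy)methyl]-7-methoxy-2,3-dihydro-1-benzofuran-5-yl}methanol
Conditions: LiAlH4, THF, 0 °C
Reagents that add atoms: none
Why: Hydride reduction of the aryl ester to the benzylic alcohol; ethers and the dihydrobenzofuran are inert.

Step 13
Reactants: 21 {(2S,3R)-2-[4-(benzyloxy)-3-methoxyphenyl]-3-[(benzyloxy)methyl]-7-methoxy-2,3-dihydro-1-benzofuran-5-yl}methanol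
Product: 22 (2S,3R)-2-[4-(benzyloxy)-3-methoxyphenyl]-3-[(benzyloxy)methyl]-5-(bromomethyl)-7-methoxy-2,3-dihydro-1-benzofuran
Conditions: CBr4, PPh3, CH2Cl2, 0 °C
Reagents that add atoms: carbon tetrabromide, BrC(Br)(Br)Br
Why: Appel reaction (alkoxyphosphonium displaced by bromide) gives the benzylic bromide under neutral conditions that do not ionise the dihydrobenzofuran.

Step 14
Reactants: 9 methyl 4-(benzyloxy)-3-(2-chloro-2-oxoethyl)-5-methoxybenzoate; 23 (4R)-4-benzyl-1,3-oxazolidin-2-one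
Product: 25 (4R)-N-arylacetyl oxazolidinone (methyl 4-(benzyloxy)-3-{2-[(4R)-4-benzyl-2-oxo-1,3-oxazolidin-3-yl]-2-oxoethyl}-5-methoxybenzoate), via lithium oxazolidinide 24 (not isolated)
Conditions: 23, n-BuLi (1.0 equiv), THF, −78 °C; then 9, −78 → 0 °C
Reagents that add atoms: none
Why: N-acylation (nucleophilic acyl substitution) of the lithiated oxazolidinone by the acid chloride as in step 6, now with the (R)-auxiliary; no new stereocentre.

Step 15
Reactants: 25 (4R)-N-arylacetyl oxazolidinone; 13 4-(benzyloxy)-3-methoxybenzaldehyde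
Product: 27 (2R,3R)-syn-aldol adduct, via boron enolate 26 (not isolated)
Conditions: n-Bu2BOTf, i-Pr2NEt, CH2Cl2, 0 °C; 13, −78 → 0 °C; pH 7 buffer, MeOH, 30 % H2O2, 0 °C
Reagents that add atoms: none
Why: Evans syn-aldol reaction with the enantiomeric auxiliary (Z-boron enolate, Zimmerman–Traxler chair), giving (2R,3R); the aryl-bearing centre is the future α-centre of the ketone.

Step 16
Reactants: 27 (2R,3R)-syn-aldol adduct
Product: 28 (2R,3R)-aldol adduct O-tert-butyldimethylsilyl ether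
Conditions: TBSOTf, 2,6-lutidine, CH2Cl2, −78 → 0 °C
Reagents that add atoms: tert-butyldimethylsilyl triflate, CC(C)(C)[Si](C)(C)OS(=O)(=O)C(F)(F)F
Why: Silylation with the silyl triflate blocks retro-aldol and marks the carbinol that later becomes the ketone; no stereocentre is touched.

Step 17
Reactants: 28 (2R,3R)-aldol adduct O-TBS ether
Product: 29 (1R,2S)-1-silyloxy-3-hydroxypropan-2-yl arene (methyl 4-(benzyloxy)-3-{(1R,2S)-1-[4-(benzyloxy)-3-methoxyphenyl]-1-[(tert-butyldimethylsilyl)oxy]-3-hydroxypropan-2-yl}-5-methoxybenzoate)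
Conditions: LiBH4, MeOH (1.5 equiv), THF, 0 °C
Reagents that add atoms: none
Why: Borohydride cleavage of the imide to the primary alcohol, chemoselective over the electron-rich aryl methyl ester and leaving the silyl ether and both stereocentres intact.

Step 18
Reactants: 29 (1R,2S)-primary alcohol
Product: 30 (1R,2S)-primary benzyl ether (methyl 4-(benzyloxy)-3-{(1R,2S)-3-(benzyloxy)-1-[4-(benzyloxy)-3-methoxyphenyl]-1-[(tert-butyldimethylsilyl)oxy]propan-2-yl}-5-methoxybenzoate)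
Conditions: 2-benzyloxy-1-methylpyridinium triflate, MgO, PhCF3, 85 °C
Reagents that add atoms: 2-benzyloxy-1-methylpyridinium triflate, C[n+]1ccccc1OCc1ccccc1.[O-]S(=O)(=O)C(F)(F)F
Why: Dudley benzylation (thermal benzyl transfer from the pyridinium salt under neutral, MgO-buffered conditions) avoids the alkoxide that would trigger 1,3-silyl migration.

Step 19
Reactants: 30 (1R,2S)-primary benzyl ether
Product: 31 {4-(benzyloxy)-3-[(1R,2S)-3-(benzyloxy)-1-[4-(benzyloxy)-3-methoxyphenyl]-1-[(tert-butyldimethylsilyl)oxy]propan-2-yl]-5-methoxyphenyl}methanol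
Conditions: LiAlH4, THF, −10 → 0 °C
Reagents that add atoms: none
Why: Hydride reduction of the aryl ester to the benzylic alcohol; silyl and benzyl ethers survive at this temperature.

Step 20
Reactants: 31 benzylic alcohol
Product: 32 benzylic bromide ({(1R,2S)-3-(benzyloxy)-1-[4-(benzyloxy)-3-methoxyphenyl]-2-[2-(benzyloxy)-5-(bromomethyl)-3-methoxyphenyl]propoxy}(tert-butyl)dimethylsilane)
Conditions: CBr4, PPh3, CH2Cl2, 0 °C
Reagents that add atoms: carbon tetrabromide, BrC(Br)(Br)Br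
Why: Appel reaction; the neutral conditions spare the acid-labile benzylic silyl ether.

Step 21
Reactants: 33 4-tert-butoxy-4-oxobutanoic acid; 23 (4R)-4-benzyl-1,3-oxazolidin-2-one
Product: 35 tert-butyl 4-[(4R)-4-benzyl-2-oxo-1,3-oxazolidin-3-yl]-4-oxobutanoate, via mixed anhydride 34 (not isolated)
Conditions: PivCl, Et3N, THF, −20 °C; then 23, LiCl, rt
Reagents that add atoms: none
Why: Mixed-anhydride N-acylation of the LiCl/Et3N-activated oxazolidinone, which attacks the unhindered succinyl carbonyl of 34; no stereocentre formed.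

Step 22
Reactants: 35 tert-butyl 4-[(4R)-4-benzyl-2-oxo-1,3-oxazolidin-3-yl]-4-oxobutanoate; 32 benzylic bromide
Product: 37 (3R)-benzylated succinate imide, via sodium enolate 36 (not isolated)
Conditions: 35 (1.5 equiv), NaHMDS, THF, −78 °C; then 32, −78 → −45 °C
Reagents that add atoms: none
Why: Evans asymmetric alkylation, in which the chelated Z-sodium enolate 36 (the imide α-CH2 is more acidic than the ester α-CH2) is benzylated on the face away from the auxiliary benzyl group, setting the (R) centre that becomes C4 of the lactone.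

Step 23
Reactants: 37 (3R)-benzylated succinate imide
Product: 39 (4R)-4-(arylmethyl)oxolan-2-one, via hydroxy ester 38 (not isolated)
Conditions: LiBH4, H2O (1 equiv), THF, 0 °C; then PPTS (10 mol %), PhMe, 80 °C
Reagents that add atoms: none
Why: Borohydride removes the auxiliary chemoselectively (the tert-butyl ester is untouched) and the γ-hydroxy ester 38 lactonises by acid-catalysed intramolecular transesterification without involving the stereocentre.

Step 24
Reactants: 39 (4R)-4-(arylmethyl)oxolan-2-one; 22 benzofuranylmethyl bromide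
Product: 41 trans-(3R,4R)-3,4-dibenzyl lactone (fully protected), via lithium enolate 40 (not isolated)
Conditions: LiHMDS, THF, −78 °C; then 22, DMPU, −78 → −40 °C
Reagents that add atoms: none
Why: Alkylation of the lactone lithium enolate 40 by the benzylic bromide (SN2) occurs anti to the C4 substituent and gives the trans-(3R,4R) lactone.

Step 25
Reactants: 41 trans-(3R,4R)-lactone silyl ether
Product: 42 secondary benzylic alcohol (the desilylated lactone)
Conditions: HF·pyridine, pyridine, THF, 0 °C → rt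
Reagents that add atoms: none
Why: Fluoride-mediated Si–O cleavage under buffered conditions frees only the secondary benzylic alcohol; benzyl ethers, lactone and dihydrobenzofuran are inert.

Step 26
Reactants: 42 secondary benzylic alcohol
Product: 43 aryl ketone (pentabenzyl ether of the target)
Conditions: Dess–Martin periodinane, NaHCO3, CH2Cl2, 0 °C → rt
Reagents that add atoms: none
Why: Dess–Martin oxidation under buffered, non-basic conditions gives the aryl ketone without enolising the adjacent aryl-bearing stereocentre, which is now (S).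

Step 27
Reactants: 43 aryl ketone pentabenzyl ether
Product: 44 CNP0111438.1
Conditions: H2 (1 atm), 20 % Pd(OH)2/C, EtOAc/EtOH, rt
Reagents that add atoms: none
Why: Catalytic hydrogenolysis removes all five benzyl ethers under neutral conditions, which should leave the electron-rich aryl ketone, the lactone, the dihydrobenzofuran and the labile α-centre untouched.

## Compound list

1 | methyl 4-hydroxy-3-methoxybenzoate (methyl vanillate) | COC(=O)c1ccc(O)c(OC)c1 | starting material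
2 | allyl bromide (3-bromoprop-1-ene) | C=CCBr | starting material
3 | methyl 3-methoxy-4-(prop-2-en-1-yloxy)benzoate | COC(=O)c1ccc(OCC=C)c(OC)c1 | intermediate
4 | methyl 5-methoxy-4-oxo-3-(prop-2-en-1-yl)cyclohexa-1,5-diene-1-carboxylate (ortho-dienone, racemic, not isolated) | COC(=O)C1=CC(CC=C)C(=O)C(OC)=C1 | intermediate
5 | methyl 4-hydroxy-3-methoxy-5-(prop-2-en-1-yl)benzoate | COC(=O)c1cc(CC=C)c(O)c(OC)c1 | intermediate
6 | methyl 4-(benzyloxy)-3-methoxy-5-(prop-2-en-1-yl)benzoate | COC(=O)c1cc(CC=C)c(OCc2ccccc2)c(OC)c1 | intermediate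
7 | methyl 4-(benzyloxy)-3-methoxy-5-(2-oxoethyl)benzoate (not isolated) | COC(=O)c1cc(CC=O)c(OCc2ccccc2)c(OC)c1 | intermediate
8 | [2-(benzyloxy)-3-methoxy-5-(methoxycarbonyl)phenyl]acetic acid | COC(=O)c1cc(CC(=O)O)c(OCc2ccccc2)c(OC)c1 | intermediate
9 | methyl 4-(benzyloxy)-3-(2-chloro-2-oxoethyl)-5-methoxybenzoate (arylacetyl chloride) | COC(=O)c1cc(CC(=O)Cl)c(OCc2ccccc2)c(OC)c1 | intermediate
10 | (4S)-4-benzyl-1,3-oxazolidin-2-one | O=C1N[C@@H](Cc2ccccc2)CO1 | starting material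
11 | lithium (4S)-4-benzyl-2-oxo-1,3-oxazolidin-3-ide (not isolated) | [Li+].O=C1[N-][C@@H](Cc2ccccc2)CO1 | intermediate
12 | methyl 4-(benzyloxy)-3-{2-[(4S)-4-benzyl-2-oxo-1,3-oxazolidin-3-yl]-2-oxoethyl}-5-methoxybenzoate | COC(=O)c1cc(CC(=O)N2[C@@H](Cc3ccccc3)COC2=O)c(OCc2ccccc2)c(OC)c1 | intermediate
13 | 4-(benzyloxy)-3-methoxybenzaldehyde | O=Cc1ccc(OCc2ccccc2)c(OC)c1 | starting material
14 | (Z)-O-dibutylboryl enolate of 12 (not isolated) | COC(=O)c1cc(/C=C(\OB(CCCC)CCCC)N2[C@@H](Cc3ccccc3)COC2=O)c(OCc2ccccc2)c(OC)c1 | intermediate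
15 | methyl 4-(benzyloxy)-3-{(1S,2S)-1-{[(4S)-4-benzyl-2-oxo-1,3-oxazolidin-3-yl]carbonyl}-2-[4-(benzyloxy)-3-methoxyphenyl]-2-hydroxyethyl}-5-methoxybenzoate | COC(=O)c1cc(OC)c(OCc2ccccc2)c(c1)[C@H](C(=O)N1[C@@H](Cc2ccccc2)COC1=O)[C@H](O)c1ccc(OCc2ccccc2)c(OC)c1 | intermediate
16 | methyl 4-(benzyloxy)-3-{(1S,2R)-1-[4-(benzyloxy)-3-methoxyphenyl]-1,3-dihydroxypropan-2-yl}-5-methoxybenzoate | COC(=O)c1cc(OC)c(OCc2ccccc2)c(c1)[C@H](CO)[C@H](O)c1ccc(OCc2ccccc2)c(OC)c1 | intermediate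
17 | methyl 3-[(1S,2R)-1,3-dihydroxy-1-(4-hydroxy-3-methoxyphenyl)propan-2-yl]-4-hydroxy-5-methoxybenzoate | COC(=O)c1cc(OC)c(O)c(c1)[C@H](CO)[C@H](O)c1ccc(O)c(OC)c1 | intermediate
18 | methyl 4-hydroxy-3-[(2R)-1-hydroxy-3-(3-methoxy-4-oxocyclohexa-2,5-dien-1-ylidene)propan-2-yl]-5-methoxybenzoate (p-quinone methide, not isolated) | COC(=O)c1cc(OC)c(O)c(c1)[C@H](CO)C=C1C=CC(=O)C(OC)=C1 | intermediate
19 | methyl (2S,3R)-2-(4-hydroxy-3-methoxyphenyl)-3-(hydroxymethyl)-7-methoxy-2,3-dihydro-1-benzofuran-5-carboxylate | COC(=O)c1cc(OC)c2c(c1)[C@H](CO)[C@@H](c1ccc(O)c(OC)c1)O2 | intermediate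
20 | methyl (2S,3R)-2-[4-(benzyloxy)-3-methoxyphenyl]-3-[(benzyloxy)methyl]-7-methoxy-2,3-dihydro-1-benzofuran-5-carboxylate | COC(=O)c1cc(OC)c2c(c1)[C@H](COCc1ccccc1)[C@@H](c1ccc(OCc3ccccc3)c(OC)c1)O2 | intermediate
21 | {(2S,3R)-2-[4-(benzyloxy)-3-methoxyphenyl]-3-[(benzyloxy)methyl]-7-methoxy-2,3-dihydro-1-benzofuran-5-yl}methanol | OCc1cc(OC)c2c(c1)[C@H](COCc1ccccc1)[C@@H](c1ccc(OCc3ccccc3)c(OC)c1)O2 | intermediate
22 | (2S,3R)-2-[4-(benzyloxy)-3-methoxyphenyl]-3-[(benzyloxy)methyl]-5-(bromomethyl)-7-methoxy-2,3-dihydro-1-benzofuran | BrCc1cc(OC)c2c(c1)[C@H](COCc1ccccc1)[C@@H](c1ccc(OCc3ccccc3)c(OC)c1)O2 | intermediate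
23 | (4R)-4-benzyl-1,3-oxazolidin-2-one | O=C1N[C@H](Cc2ccccc2)CO1 | starting material
24 | lithium (4R)-4-benzyl-2-oxo-1,3-oxazolidin-3-ide (not isolated) | [Li+].O=C1[N-][C@H](Cc2ccccc2)CO1 | intermediate
25 | methyl 4-(benzyloxy)-3-{2-[(4R)-4-benzyl-2-oxo-1,3-oxazolidin-3-yl]-2-oxoethyl}-5-methoxybenzoate | COC(=O)c1cc(CC(=O)N2[C@H](Cc3ccccc3)COC2=O)c(OCc2ccccc2)c(OC)c1 | intermediate
26 | (Z)-O-dibutylboryl enolate of 25 (not isolated) | COC(=O)c1cc(/C=C(\OB(CCCC)CCCC)N2[C@H](Cc3ccccc3)COC2=O)c(OCc2ccccc2)c(OC)c1 | intermediate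
27 | methyl 4-(benzyloxy)-3-{(1R,2R)-1-{[(4R)-4-benzyl-2-oxo-1,3-oxazolidin-3-yl]carbonyl}-2-[4-(benzyloxy)-3-methoxyphenyl]-2-hydroxyethyl}-5-methoxybenzoate | COC(=O)c1cc(OC)c(OCc2ccccc2)c(c1)[C@@H](C(=O)N1[C@H](Cc2ccccc2)COC1=O)[C@@H](O)c1ccc(OCc2ccccc2)c(OC)c1 | intermediate
28 | methyl 4-(benzyloxy)-3-{(1R,2R)-1-{[(4R)-4-benzyl-2-oxo-1,3-oxazolidin-3-yl]carbonyl}-2-[4-(benzyloxy)-3-methoxyphenyl]-2-[(tert-butyldimethylsilyl)oxy]ethyl}-5-methoxybenzoate | COC(=O)c1cc(OC)c(OCc2ccccc2)c(c1)[C@@H](C(=O)N1[C@H](Cc2ccccc2)COC1=O)[C@@H](O[Si](C)(C)C(C)(C)C)c1ccc(OCc2ccccc2)c(OC)c1 | intermediate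
29 | methyl 4-(benzyloxy)-3-{(1R,2S)-1-[4-(benzyloxy)-3-methoxyphenyl]-1-[(tert-butyldimethylsilyl)oxy]-3-hydroxypropan-2-yl}-5-methoxybenzoate | COC(=O)c1cc(OC)c(OCc2ccccc2)c(c1)[C@@H](CO)[C@@H](O[Si](C)(C)C(C)(C)C)c1ccc(OCc2ccccc2)c(OC)c1 | intermediate
30 | methyl 4-(benzyloxy)-3-{(1R,2S)-3-(benzyloxy)-1-[4-(benzyloxy)-3-methoxyphenyl]-1-[(tert-butyldimethylsilyl)oxy]propan-2-yl}-5-methoxybenzoate | COC(=O)c1cc(OC)c(OCc2ccccc2)c(c1)[C@@H](COCc1ccccc1)[C@@H](O[Si](C)(C)C(C)(C)C)c1ccc(OCc2ccccc2)c(OC)c1 | intermediate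
31 | {4-(benzyloxy)-3-[(1R,2S)-3-(benzyloxy)-1-[4-(benzyloxy)-3-methoxyphenyl]-1-[(tert-butyldimethylsilyl)oxy]propan-2-yl]-5-methoxyphenyl}methanol | OCc1cc(OC)c(OCc2ccccc2)c(c1)[C@@H](COCc1ccccc1)[C@@H](O[Si](C)(C)C(C)(C)C)c1ccc(OCc2ccccc2)c(OC)c1 | intermediate
32 | {(1R,2S)-3-(benzyloxy)-1-[4-(benzyloxy)-3-methoxyphenyl]-2-[2-(benzyloxy)-5-(bromomethyl)-3-methoxyphenyl]propoxy}(tert-butyl)dimethylsilane | BrCc1cc(OC)c(OCc2ccccc2)c(c1)[C@@H](COCc1ccccc1)[C@@H](O[Si](C)(C)C(C)(C)C)c1ccc(OCc2ccccc2)c(OC)c1 | intermediate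
33 | 4-tert-butoxy-4-oxobutanoic acid (mono-tert-butyl succinate) | CC(C)(C)OC(=O)CCC(=O)O | starting material
34 | 4-tert-butoxy-4-oxobutanoic pivalic anhydride (not isolated) | CC(C)(C)OC(=O)CCC(=O)OC(=O)C(C)(C)C | intermediate
35 | tert-butyl 4-[(4R)-4-benzyl-2-oxo-1,3-oxazolidin-3-yl]-4-oxobutanoate | CC(C)(C)OC(=O)CCC(=O)N1[C@H](Cc2ccccc2)COC1=O | intermediate
36 | sodium (Z)-enolate of 35 (not isolated) | CC(C)(C)OC(=O)C/C=C(\[O-])N1[C@H](Cc2ccccc2)COC1=O.[Na+] | intermediate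
37 | tert-butyl (3R)-3-{[(4R)-4-benzyl-2-oxo-1,3-oxazolidin-3-yl]carbonyl}-4-{4-(benzyloxy)-3-[(1R,2S)-3-(benzyloxy)-1-[4-(benzyloxy)-3-methoxyphenyl]-1-[(tert-butyldimethylsilyl)oxy]propan-2-yl]-5-methoxyphenyl}butanoate | CC(C)(C)OC(=O)C[C@@H](Cc1cc(OC)c(OCc2ccccc2)c(c1)[C@@H](COCc1ccccc1)[C@@H](O[Si](C)(C)C(C)(C)C)c1ccc(OCc2ccccc2)c(OC)c1)C(=O)N1[C@H](Cc2ccccc2)COC1=O | intermediate
38 | tert-butyl (3R)-4-{4-(benzyloxy)-3-[(1R,2S)-3-(benzyloxy)-1-[4-(benzyloxy)-3-methoxyphenyl]-1-[(tert-butyldimethylsilyl)oxy]propan-2-yl]-5-methoxyphenyl}-3-(hydroxymethyl)butanoate (not isolated) | CC(C)(C)OC(=O)C[C@@H](Cc1cc(OC)c(OCc2ccccc2)c(c1)[C@@H](COCc1ccccc1)[C@@H](O[Si](C)(C)C(C)(C)C)c1ccc(OCc2ccccc2)c(OC)c1)CO | intermediate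
39 | (4R)-4-({4-(benzyloxy)-3-[(1R,2S)-3-(benzyloxy)-1-[4-(benzyloxy)-3-methoxyphenyl]-1-[(tert-butyldimethylsilyl)oxy]propan-2-yl]-5-methoxyphenyl}methyl)oxolan-2-one | O=C1C[C@@H](Cc2cc(OC)c(OCc3ccccc3)c(c2)[C@@H](COCc2ccccc2)[C@@H](O[Si](C)(C)C(C)(C)C)c2ccc(OCc3ccccc3)c(OC)c2)CO1 | intermediate
40 | lithium enolate of 39 (not isolated) | [Li+].[O-]C1=C[C@@H](Cc2cc(OC)c(OCc3ccccc3)c(c2)[C@@H](COCc2ccccc2)[C@@H](O[Si](C)(C)C(C)(C)C)c2ccc(OCc3ccccc3)c(OC)c2)CO1 | intermediate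
41 | (3R,4R)-3-({(2S,3R)-2-[4-(benzyloxy)-3-methoxyphenyl]-3-[(benzyloxy)methyl]-7-methoxy-2,3-dihydro-1-benzofuran-5-yl}methyl)-4-({4-(benzyloxy)-3-[(1R,2S)-3-(benzyloxy)-1-[4-(benzyloxy)-3-methoxyphenyl]-1-[(tert-butyldimethylsilyl)oxy]propan-2-yl]-5-methoxyphenyl}methyl)oxolan-2-one | COc1cc([C@H](O[Si](C)(C)C(C)(C)C)[C@H](COCc2ccccc2)c2cc(C[C@H]3COC(=O)[C@@H]3Cc3cc(OC)c4c(c3)[C@H](COCc3ccccc3)[C@@H](c3ccc(OCc5ccccc5)c(OC)c3)O4)cc(OC)c2OCc2ccccc2)ccc1OCc1ccccc1 | intermediate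
42 | (3R,4R)-3-({(2S,3R)-2-[4-(benzyloxy)-3-methoxyphenyl]-3-[(benzyloxy)methyl]-7-methoxy-2,3-dihydro-1-benzofuran-5-yl}methyl)-4-({4-(benzyloxy)-3-[(1R,2S)-3-(benzyloxy)-1-[4-(benzyloxy)-3-methoxyphenyl]-1-hydroxypropan-2-yl]-5-methoxyphenyl}methyl)oxolan-2-one | COc1cc([C@H](O)[C@H](COCc2ccccc2)c2cc(C[C@H]3COC(=O)[C@@H]3Cc3cc(OC)c4c(c3)[C@H](COCc3ccccc3)[C@@H](c3ccc(OCc5ccccc5)c(OC)c3)O4)cc(OC)c2OCc2ccccc2)ccc1OCc1ccccc1 | intermediate
43 | (3R,4R)-3-({(2S,3R)-2-[4-(benzyloxy)-3-methoxyphenyl]-3-[(benzyloxy)methyl]-7-methoxy-2,3-dihydro-1-benzofuran-5-yl}methyl)-4-({4-(benzyloxy)-3-[(2S)-3-(benzyloxy)-1-[4-(benzyloxy)-3-methoxyphenyl]-1-oxopropan-2-yl]-5-methoxyphenyl}methyl)oxolan-2-one | COc1cc(C(=O)[C@H](COCc2ccccc2)c2cc(C[C@H]3COC(=O)[C@@H]3Cc3cc(OC)c4c(c3)[C@H](COCc3ccccc3)[C@@H](c3ccc(OCc5ccccc5)c(OC)c3)O4)cc(OC)c2OCc2ccccc2)ccc1OCc1ccccc1 | intermediate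
44 | CNP0111438.1: (3R,4R)-3-{[(2S,3R)-2-(4-hydroxy-3-methoxyphenyl)-3-(hydroxymethyl)-7-methoxy-2,3-dihydro-1-benzofuran-5-yl]methyl}-4-({4-hydroxy-3-[(2S)-3-hydroxy-1-(4-hydroxy-3-methoxyphenyl)-1-oxopropan-2-yl]-5-methoxyphenyl}methyl)oxolan-2-one | COc1cc(C(=O)[C@H](CO)c2cc(C[C@H]3COC(=O)[C@@H]3Cc3cc(OC)c4c(c3)[C@H](CO)[C@@H](c3ccc(O)c(OC)c3)O4)cc(OC)c2O)ccc1O | target

## Step count and risks

Total step count: 27. Longest linear sequence: 18 steps (1–5, 14–20, 22–27, from methyl vanillate), which is two thirds of the total. The other branches are steps 6–13 (benzofuran bromide 22) and step 21 (imide 35).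

Step 7 is the first likely failure, and step 15 runs the same reaction in the enantiomeric series and shares the risk. Aldolates of arylacetyl imides revert easily by retro-aldol and the electron-rich aldehyde 13 is a sluggish acceptor. The fallback sets out from acid 8 and changes both auxiliary and enolate. EDC·HCl/DMAP coupling of 8 with (4S)-4-benzyl-1,3-thiazolidine-2-thione gives the N-acyl thiazolidinethione F1. Its chlorotitanium enolate (TiCl4, i-Pr2NEt, NMP, CH2Cl2, −78 → 0 °C) adds to 13 to give the Evans-syn adduct F2. The thione auxiliary is a much better leaving group than the oxazolidinone, so NaBH4 in THF/EtOH at 0 °C displaces it before retro-aldol can compete, and the route is rejoined at diol 16.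

Step 24 is the second. The enolate of the heavily substituted lactone 39 and the ionisable p-alkoxybenzyl bromide 22 may give low conversion or decomposition of the bromide. The fallback sets out from alcohol 21 and replaces the alkylation by an aldol addition followed by radical deoxygenation. MnO2 (CH2Cl2, rt) oxidises 21 to the benzofuran-5-carbaldehyde F3. The lithium enolate 40 of lactone 39 adds to F3 at −78 °C, again anti to the C4 substituent, to give the β-hydroxy lactone F4 as a mixture of carbinol epimers. PhOC(S)Cl/pyridine converts this into the phenyl thionocarbonate F5. Bu3SnH/AIBN (PhMe, 80 °C, Barton–McCombie deoxygenation) removes the benzylic oxygen of both epimers and comes back at 41.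

Step 27 is the third. Five benzyl ethers, two of them on primary alcohols, must be hydrogenolysed next to an aryl ketone with an enolisable α-centre and the benzylic C2–O bond of the dihydrobenzofuran, so over-reduction or epimerisation is possible. The fallback sets out from alcohol 42 and removes the benzyl groups before the ketone exists. Hydrogenolysis of 42 (H2, Pd(OH)2/C, EtOAc, kept neutral) gives the hexol F6. TBSCl/imidazole (DMF, 0 °C) silylates the three phenols and the two primary alcohols but not the hindered secondary benzylic carbinol, giving the pentakis-silyl ether F7. Dess–Martin oxidation (NaHCO3, CH2Cl2) gives the silylated ketone F8. HF·pyridine/pyridine (THF, 0 °C) then releases 44 without any reductive step in the presence of the ketone.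

## Further compounds

F1 | step 7 | methyl 4-(benzyloxy)-3-{2-[(4S)-4-benzyl-2-thioxo-1,3-thiazolidin-3-yl]-2-oxoethyl}-5-methoxybenzoate | COC(=O)c1cc(CC(=O)N2[C@@H](Cc3ccccc3)CSC2=S)c(OCc2ccccc2)c(OC)c1
F2 | step 7 | methyl 4-(benzyloxy)-3-{(1S,2S)-1-{[(4S)-4-benzyl-2-thioxo-1,3-thiazolidin-3-yl]carbonyl}-2-[4-(benzyloxy)-3-methoxyphenyl]-2-hydroxyethyl}-5-methoxybenzoate | COC(=O)c1cc(OC)c(OCc2ccccc2)c(c1)[C@H](C(=O)N1[C@@H](Cc2ccccc2)CSC1=S)[C@H](O)c1ccc(OCc2ccccc2)c(OC)c1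
F3 | step 24 | (2S,3R)-2-[4-(benzyloxy)-3-methoxyphenyl]-3-[(benzyloxy)methyl]-7-methoxy-2,3-dihydro-1-benzofuran-5-carbaldehyde | O=Cc1cc(OC)c2c(c1)[C@H](COCc1ccccc1)[C@@H](c1ccc(OCc3ccccc3)c(OC)c1)O2
F4 | step 24 | compound 41 carrying a hydroxy group on the CH2 that links lactone C3 to the benzofuran (β-hydroxy lactone, both carbinol epimers) | COc1cc([C@H](O[Si](C)(C)C(C)(C)C)[C@H](COCc2ccccc2)c2cc(C[C@H]3COC(=O)[C@@H]3C(O)c3cc(OC)c4c(c3)[C@H](COCc3ccccc3)[C@@H](c3ccc(OCc5ccccc5)c(OC)c3)O4)cc(OC)c2OCc2ccccc2)ccc1OCc1ccccc1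
F5 | step 24 | O-phenyl thionocarbonate of F4 (both epimers) | COc1cc([C@H](O[Si](C)(C)C(C)(C)C)[C@H](COCc2ccccc2)c2cc(C[C@H]3COC(=O)[C@@H]3C(OC(=S)Oc3ccccc3)c3cc(OC)c4c(c3)[C@H](COCc3ccccc3)[C@@H](c3ccc(OCc5ccccc5)c(OC)c3)O4)cc(OC)c2OCc2ccccc2)ccc1OCc1ccccc1
F6 | step 27 | (3R,4R)-3-{[(2S,3R)-2-(4-hydroxy-3-methoxyphenyl)-3-(hydroxymethyl)-7-methoxy-2,3-dihydro-1-benzofuran-5-yl]methyl}-4-({3-[(1R,2S)-1,3-dihydroxy-1-(4-hydroxy-3-methoxyphenyl)propan-2-yl]-4-hydroxy-5-methoxyphenyl}methyl)oxolan-2-one | COc1cc([C@H](O)[C@H](CO)c2cc(C[C@H]3COC(=O)[C@@H]3Cc3cc(OC)c4c(c3)[C@H](CO)[C@@H](c3ccc(O)c(OC)c3)O4)cc(OC)c2O)ccc1O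
F7 | step 27 | F6 with tert-butyldimethylsilyl ethers on its three phenols and two primary alcohols (secondary carbinol free) | COc1cc([C@H](O)[C@H](CO[Si](C)(C)C(C)(C)C)c2cc(C[C@H]3COC(=O)[C@@H]3Cc3cc(OC)c4c(c3)[C@H](CO[Si](C)(C)C(C)(C)C)[C@@H](c3ccc(O[Si](C)(C)C(C)(C)C)c(OC)c3)O4)cc(OC)c2O[Si](C)(C)C(C)(C)C)ccc1O[Si](C)(C)C(C)(C)C
F8 | step 27 | pentakis(tert-butyldimethylsilyl) ether of the target (ketone from F7) | COc1cc(C(=O)[C@H](CO[Si](C)(C)C(C)(C)C)c2cc(C[C@H]3COC(=O)[C@@H]3Cc3cc(OC)c4c(c3)[C@H](CO[Si](C)(C)C(C)(C)C)[C@@H](c3ccc(O[Si](C)(C)C(C)(C)C)c(OC)c3)O4)cc(OC)c2O[Si](C)(C)C(C)(C)C)ccc1O[Si](C)(C)C(C)(C)C
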